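C1 is the carbinol carbon bearing the crotonoyl group (C2–C4, C15). The seven-membered ring runs C1, C5 (acyloxy), C6 (lactone O), C7, C8, C9 (OH), C10 (methyl C14). The lactone ring is O–C6–C7–C11(=C13)–C12.
Cuts: the C12 lactone goes back to a methyl lactol ether, the O5–acyl bond is cut, and C5–OH goes back to the C5 ketone. The ring bond C1–C10 is then returned to C5–C10 (retro α-ketol shift), and C5–C1 is cut to a cyclohexanone and (E)-1-diazopent-3-en-2-one.
Enabling feature: at the C5-ketone level C1 is the carbinol carbon of an α-hydroxy-β-diketone (C5=O, C1–OH, C2=O), the product pattern of a ketol shift. Taking C1 out of the seven-membered ring leaves the all-equatorial cyclohexanone C5–C6–C7–C8–C9–C10, whose carbons together with C11–C14 are those of carvone.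
Forward: the five-membered O-ring is closed first on (S)-carvone and kept as a lactol ether so that it is no Michael acceptor. C9 and C10 are set on the six-membered ring, the C1–C4/C15 chain is joined to C5, the seven-membered ring is formed last by ring enlargement, and the lactone level is restored in the final step.
Stereochemistry: C7 comes from (S)-carvone, C6 from enolate hydroxylation anti to C7, C9 from hydroxyl-directed epoxidation, C10 from axial protonation, C1 from the stereospecific 1,2-shift, C5 from hydride delivery by the C1 hydroxyl, and the ester centre from (R)-2-methylbutanoic acid.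

Key step: step 11

Remark on descriptors: the carbocycle is viewed with C5→C6→C7→C8→C9→C10(→C1) running clockwise. β points toward the viewer (the face of H-6 and of the C7–C11 bond) and α points away.
Remark on supply: (S)-carvone, (E)-pent-3-en-2-one and (R)-2-methylbutanoic acid are taken as commercial.
Remark on C12: the acetal carbon is drawn as the anomer with OMe cis to H-6. This centre is erased in step 15, so its configuration has no consequence. Lactols 4 and 22 are anomeric mixtures and carry no descriptor at C12.

Step 1
Reactants: 1 (S)-(+)-carvone
Product: 3 (5R,6R)-6-hydroxycarvone, via lithium dienolate 2 (not isolated)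
Conditions: LDA, THF, −78 °C; 2-(phenylsulfonyl)-3-phenyloxaziridine, −78 °C; AcOH quench
Reagents that add atoms: 2-(phenylsulfonyl)-3-phenyloxaziridine, O=S(=O)(c1ccccc1)N1OC1c1ccccc1
Why: Kinetic α′-deprotonation gives the cross-conjugated dienolate, and enolate hydroxylation by the N-sulfonyloxaziridine takes place anti to the C7 isopropenyl group, which sets C6 with its hydroxyl α (trans, diequatorial, also the thermodynamic ketol).

Step 2
Reactants: 3 (5R,6R)-6-hydroxycarvone
Product: 5 enone methyl lactol ether, via lactol 4 (not isolated)
Conditions: SeO2, 1,4-dioxane, 70 °C; filtration and solvent exchange; MeOH, PPTS (cat.), 4 Å molecular sieves, 23 °C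
Reagents that add atoms: methanol, CO
Why: Riley allylic oxidation takes the methyl group C12 of the electron-rich 1,1-disubstituted alkene to the enal (the enone alkene is deactivated), the equatorial C6 hydroxyl closes on it to the trans-fused lactol, and acid-catalysed acetalisation (the aldehyde oxygen leaves as water) fixes the five-membered O-ring as a methyl lactol ether that is no Michael acceptor.

Step 3
Reactants: 5 enone methyl lactol ether
Product: 6 allylic alcohol (C5–OH β)
Conditions: NaBH4, CeCl3·7H2O, MeOH, −78 °C
Reagents that add atoms: none
Why: Luche reduction is 1,2-selective, and axial hydride attack on the α face of the locked enone gives the pseudo-equatorial β C5 alcohol, cis to the C7–C11 bond as in the reduction of carvone to cis-carveol.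

Step 4
Reactants: 6 allylic alcohol (C5–OH β)
Product: 7 β-epoxy alcohol
Conditions: VO(acac)2 (cat.), t-BuOOH, CH2Cl2, 0 °C
Reagents that add atoms: tert-butyl hydroperoxide, CC(C)(C)OO
Why: Vanadium-catalysed hydroxyl-directed epoxidation delivers oxygen to the allylic C9=C10 bond syn to the β C5 hydroxyl and leaves the remote exocyclic alkene untouched, which sets C9–O β, the face that nucleophilic epoxidation of the enone would not reach.

Step 5
Reactants: 7 β-epoxy alcohol
Product: 8 β-epoxy ketone
Conditions: (n-Pr4N)RuO4 (5 mol %), N-methylmorpholine N-oxide, 4 Å molecular sieves, CH2Cl2, 23 °C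
Reagents that add atoms: none
Why: Ley–Griffith oxidation under neutral conditions returns the C5 ketone without touching the epoxide, acetal or alkene, and no stereocentre is affected.

Step 6
Reactants: 8 β-epoxy ketone
Product: 9 β-hydroxy ketone (all-equatorial)
Conditions: Cp2TiCl2, Zn dust, THF, 23 °C; then 8, THF/MeOH, −78 °C
Reagents that add atoms: none
Why: Cp2TiCl (trivalent titanium) opens the oxirane of the α,β-epoxy ketone by inner-sphere homolysis of the C10–O bond and a second equivalent gives the titanium enolate, whose axial protonation from the β face leaves the C14 methyl equatorial (α) next to the retained β C9 hydroxyl, while the C6–O bond survives because this mild reductant forms no ketyl.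

Step 7
Reactants: 9 β-hydroxy ketone (all-equatorial)
Product: 10 silyl ether ketone
Conditions: TBSCl, imidazole, DMF, 23 °C
Reagents that add atoms: tert-butyldimethylsilyl chloride, CC(C)(C)[Si](C)(C)Cl
Why: Standard silylation of the unhindered equatorial secondary alcohol under mildly basic conditions avoids β-elimination, spares the acetal and keeps O9 out of the later esterification.

Step 8
Reactants: 11 (E)-pent-3-en-2-one
Product: 14 (E)-1-diazopent-3-en-2-one, via lithium enolate 12 (not isolated), via trifluoroacetyl diketone 13 (not isolated)
Conditions: LiN(SiMe3)2, THF, −78 °C; CF3CO2CH2CF3; aq HCl work-up; 4-acetamidobenzenesulfonyl azide, Et3N, H2O, MeCN, 23 °C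
Reagents that add atoms: 4-acetamidobenzenesulfonyl azide, CC(=O)Nc1ccc(cc1)S(=O)(=O)N=[N+]=[N-]
Why: Detrifluoroacetylative diazo transfer works because kinetic trifluoroacetylation of the methyl group activates it for diazo transfer with loss of the trifluoroacetyl group, which avoids exposing the enone to diazomethane and keeps the (E)-alkene.

Step 9
Reactants: 14 (E)-1-diazopent-3-en-2-one; 10 silyl ether ketone
Product: 16 diazo carbinol, via lithiated diazo ketone 15 (not isolated)
Conditions: LDA (1.0 equiv to 14), THF, −78 °C; then 10, −78 °C; AcOH quench at −78 °C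
Reagents that add atoms: none
Why: Aldol-type addition of the α-lithiated diazo ketone (the diazo carbon is the kinetic α′ site of the enone) to the activated α-alkoxy ketone is reversible and follows equatorial attack, so the bulky diazoacyl group sits equatorial (β) and the helper C5 hydroxyl axial (α).

Step 10
Reactants: 16 diazo carbinol
Product: 17 hydroxy 1,2-diketone
Conditions: dimethyldioxirane (1.1 equiv, acetone solution), CH2Cl2, −40 °C
Reagents that add atoms: dimethyldioxirane, CC1(C)OO1
Why: Dimethyldioxirane transfers oxygen to the nucleophilic diazo carbon with loss of N2 (diazo-to-carbonyl oxidation) far faster than it epoxidises the inductively deactivated exocyclic alkene or the enone, so one equivalent at low temperature gives the vicinal diketone without touching C5.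

Step 11
Reactants: 17 hydroxy 1,2-diketone
Product: 18 ring-enlarged 2-crotonoyl-2-hydroxycycloheptanone
Conditions: Cu(OTf)2 (10 mol %), 2,2'-bipyridine (12 mol %), 2,6-di-tert-butylpyridine (20 mol %), 4 Å molecular sieves, CH2Cl2, 23 °C
Reagents that add atoms: none
Why: Divalent copper binds the s-cis C1/C2 diketone of 17 with the axial C5 hydroxyl held syn to the C1 carbonyl, so that the C5–C10 bond stands perpendicular to that carbonyl and shifts suprafacially from C5 to C1 while C5–OH collapses to the C5 ketone (α-ketol or acyloin rearrangement). The closest known reactions are the Lewis-acid ring enlargements of 1-acylcycloalkanols (D-homoannulation of 17-hydroxy-20-keto steroids) and the copper-triflate-catalysed isomerisation of β-hydroxy-α-dicarbonyl compounds to α-hydroxy-β-dicarbonyl compounds, which runs downhill because a vicinal diketone is traded for a chelated 1,3-diketone. The seven-membered ring is closed by ring enlargement, that is by a 1,2-alkyl shift that inserts C1 between C5 and C10 of the cyclohexane, not by an end-to-end cyclisation. The only new stereocentre, C1, is fixed by the C5 carbinol configuration of step 9: with the side chain equatorial and O5 syn to O1, C10 can reach only the face of C1 that leaves the hydroxyl α (cis to the C14 methyl) and the crotonoyl group β and equatorial, and C10 itself migrates with retention. The step needs migration of C10 rather than C6, which is secured because C6 bears the electron-withdrawing ring oxygen and because the rotamer that aligns C5–C6 pushes the acyl chain against the C14 methyl group. A second shift of the crotonoyl group from C1 to C5 is held back because in the copper chelate of 18 the C1–C2 bond lies in the plane of the C5 carbonyl.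

Step 12
Reactants: 18 ring-enlarged 2-crotonoyl-2-hydroxycycloheptanone
Product: 19 trans-C1,C5-diol
Conditions: Me4NBH(OAc)3, MeCN/AcOH, −30 °C
Reagents that add atoms: none
Why: In this hydroxyl-directed reduction (Evans–Saksena type) the α C1 hydroxyl exchanges onto boron and delivers hydride to the α face of the adjacent, more electrophilic α-alkoxy C5 ketone in preference to the conjugated C2 ketone, which gives the β C5 alcohol trans to O1 and to O6.

Step 13
Reactants: 19 trans-C1,C5-diol; 20 (R)-2-methylbutanoic acid
Product: 21 C5 (R)-2-methylbutanoate
Conditions: DCC, DMAP (cat.), CH2Cl2, 0 to 23 °C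
Reagents that add atoms: none
Why: Steglich esterification acylates the only free secondary hydroxyl (O9 is silylated, O1 is tertiary) under conditions that do not racemise the α-branched acid, so the (R) centre is carried over unchanged.

Step 14
Reactants: 21 C5 (R)-2-methylbutanoate
Product: 22 deprotected lactol
Conditions: 48% aq HF, MeCN, 0 to 23 °C
Reagents that add atoms: water, O
Why: Aqueous HF cleaves the silyl ether through Si–F bond formation and its acidity hydrolyses the allylic methyl acetal to the lactol in the same operation, while the ester, the ketol and the enone are stable to these conditions.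

Step 15
Reactants: 22 deprotected lactol
Product: 23 target CNP0331957.3
Conditions: activated MnO2, CH2Cl2, 23 °C
Reagents that add atoms: none
Why: Activated MnO2 oxidises the allylic lactol chemoselectively to the α-methylene-γ-butyrolactone and leaves the non-allylic C9 alcohol and the tertiary C1 alcohol untouched, which gives the target.

Compound list
1 | (S)-(+)-carvone | CC1=CC[C@@H](CC1=O)C(C)=C | starting material
2 | lithium cross-conjugated dienolate of carvone (O–Li on C5, C5=C6) | [Li+].[O-]C1=C[C@@H](C(C)=C)CC=C1C | intermediate
3 | (5R,6R)-6-hydroxycarvone; C6–OH α, trans to the isopropenyl group on C7 | CC1=CC[C@H](C(C)=C)[C@@H](O)C1=O | intermediate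
4 | enone lactol; trans-fused 2-hydroxy-3-methylenetetrahydrofuran on C6 (O, α) and C7 (C11, β), anomeric mixture | CC1=CC[C@@H]2C(=C)C(O)O[C@H]2C1=O | intermediate
5 | enone methyl lactol ether; as 4 but with OMe on C12 cis to H-6 | CC1=CC[C@@H]2C(=C)[C@H](OC)O[C@H]2C1=O | intermediate
6 | allylic alcohol; C5–OH β, trans to O6 | CC1=CC[C@@H]2C(=C)[C@H](OC)O[C@H]2[C@@H]1O | intermediate
7 | β-epoxy alcohol; C9–C10 oxirane on the β face, C14 methyl α, C5–OH β | C[C@@]12O[C@@H]1C[C@@H]3C(=C)[C@H](OC)O[C@H]3[C@@H]2O | intermediate
8 | β-epoxy ketone; C5 ketone, C9–C10 oxirane β | C[C@@]12O[C@@H]1C[C@@H]3C(=C)[C@H](OC)O[C@H]3C2=O | intermediate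
9 | β-hydroxy ketone; C9–OH β, C14 methyl α, O6 α, C11 β, all equatorial | C[C@H]1[C@H](O)C[C@@H]2C(=C)[C@H](OC)O[C@H]2C1=O | intermediate
10 | silyl ether ketone; 9 with O9–TBS | C[C@H]1[C@H](O[Si](C)(C)C(C)(C)C)C[C@@H]2C(=C)[C@H](OC)O[C@H]2C1=O | intermediate
11 | (E)-pent-3-en-2-one | C/C=C/C(C)=O | starting material
12 | kinetic lithium enolate of 11 | [Li+].[O-]C(=C)/C=C/C | intermediate
13 | (E)-1,1,1-trifluorohept-5-ene-2,4-dione | C/C=C/C(=O)CC(=O)C(F)(F)F | intermediate
14 | (E)-1-diazopent-3-en-2-one | C/C=C/C(=O)C=[N+]=[N-] | intermediate
15 | (E)-1-diazo-1-lithiopent-3-en-2-one | C/C=C/C(=O)C([Li])=[N+]=[N-] | intermediate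
16 | diazo carbinol; C5–OH α (axial), C5–C1(=N2)–C2(=O)–CH=CH–CH3 β (equatorial) | C[C@H]1[C@H](O[Si](C)(C)C(C)(C)C)C[C@@H]2C(=C)[C@H](OC)O[C@H]2[C@]1(O)C(=[N+]=[N-])C(=O)/C=C/C | intermediate
17 | hydroxy 1,2-diketone; as 16 but with C1=O | C[C@H]1[C@H](O[Si](C)(C)C(C)(C)C)C[C@@H]2C(=C)[C@H](OC)O[C@H]2[C@]1(O)C(=O)C(=O)/C=C/C | intermediate
18 | ring-enlarged ketol; seven-membered ring, C5 ketone, C1–OH α, (E)-crotonoyl on C1 β | C[C@H]1[C@H](O[Si](C)(C)C(C)(C)C)C[C@@H]2C(=C)[C@H](OC)O[C@H]2C(=O)[C@]1(O)C(=O)/C=C/C | intermediate
19 | trans-C1,C5-diol; C5–OH β, C1–OH α | C[C@H]1[C@H](O[Si](C)(C)C(C)(C)C)C[C@@H]2C(=C)[C@H](OC)O[C@H]2[C@H](O)[C@]1(O)C(=O)/C=C/C | intermediate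
20 | (R)-2-methylbutanoic acid | CC[C@@H](C)C(=O)O | starting material
21 | C5 (R)-2-methylbutanoate of 19 | C[C@H]1[C@H](O[Si](C)(C)C(C)(C)C)C[C@@H]2C(=C)[C@H](OC)O[C@H]2[C@H](OC(=O)[C@H](C)CC)[C@]1(O)C(=O)/C=C/C | intermediate
22 | deprotected lactol; free C9–OH β, C1–OH α, C12 lactol as anomeric mixture | C[C@H]1[C@H](O)C[C@@H]2C(=C)C(O)O[C@H]2[C@H](OC(=O)[C@H](C)CC)[C@]1(O)C(=O)/C=C/C | intermediate
23 | CNP0331957.3 | C=C1C(=O)O[C@@H]2[C@@H]1C[C@@H](O)[C@H](C)[C@@](O)(C(=O)/C=C/C)[C@H]2OC(=O)[C@H](C)CC | target

Total step count: 15. Longest linear sequence: 14 (steps 1–7 and 9–15).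

Steps most likely to fail

Step 11. The shift may stall for lack of driving force in a six-to-seven enlargement. C6 may migrate in place of C10. O5 may close reversibly on the enone by 6-endo oxa-Michael addition, or the product may drift on by an acyl shift. The fallback sets out from diazo carbinol 16. Rh2(OAc)4 in CH2Cl2 expels nitrogen, and the carbenoid forces an irreversible 1,2-shift of C10 to give the ring-enlarged 2-crotonoylcycloheptanone F1. Its enolate is then hydroxylated at C1 with an enantiopure (camphorsulfonyl)oxaziridine, the reagent enantiomer being chosen to reinforce attack on the α face. The route is rejoined at 18.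

Step 9. The lithiated diazo enone may be lost to γ-deprotonation or self-condensation, and the adduct of the hindered ketone may revert. The fallback sets out from ketone 10 and enone 11. The kinetic lithium enolate 12 adds to 10 in an aldol reaction to give the β-hydroxy ketone F2, which carries C1 as a methylene group. A Riley oxidation (SeO2, aqueous dioxane) of this activated methylene then gives the vicinal diketone. The route is rejoined at 17, and no diazo compound is used.

Step 12. Chemoselectivity may be lost through hydride delivery from the C1-bound borohydride to the C2 enone carbonyl. The fallback sets out from 18. Both ketones are reduced on purpose with excess Me4NBH(OAc)3 at higher temperature to give the triol F3, in which C5 is still set by delivery from the α C1 hydroxyl. MnO2 then re-oxidises only the allylic C2 alcohol. The route is rejoined at 19.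

Further compounds
F1 | step 11 | ring-enlarged 2-crotonoylcycloheptanone (C1–H, enolisable β-diketone) | C[C@H]1[C@H](O[Si](C)(C)C(C)(C)C)C[C@@H]2C(=C)[C@H](OC)O[C@H]2C(=O)C1C(=O)/C=C/C
F2 | step 9 | aldol adduct, C5–OH α, C5–CH2–C(=O)–CH=CH–CH3 β | C[C@H]1[C@H](O[Si](C)(C)C(C)(C)C)C[C@@H]2C(=C)[C@H](OC)O[C@H]2[C@]1(O)CC(=O)/C=C/C
F3 | step 12 | triol, C5–OH β, C1–OH α, allylic C2–OH as epimer mixture | C[C@H]1[C@H](O[Si](C)(C)C(C)(C)C)C[C@@H]2C(=C)[C@H](OC)O[C@H]2[C@H](O)[C@]1(O)C(O)/C=C/C
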